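The data are simulated for substances that don't exist; noise was put on by code.

J is the catalyst in a closed, stirred flask where L turns into Z and Z into G, and I must say what stands at the asked time with less J than in either earlier run.

common to all: L 0.10 M

| flask | J | remark | time |
|---|---|---|---|
| autumn | 0.24 mM | run made earlier |  |
| spring | 0.37 mM | run made earlier |  |
| flask | 0.17 mM |  | 4.0 h |

| run | time / h | Z / % | G / % |
|---|---|---|---|
| autumn | 0.417 | 41.3 | 5.4 |
| autumn | 1.00 | 55.4 | 17.4 |
| autumn | 2.00 | 56.1 | 28.6 |
| autumn | 3.00 | 53.7 | 33.0 |
| spring | 0.833 | 57.5 | 21.2 |
| spring | 1.50 | 55.7 | 30.7 |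
| spring | 2.50 | 54.7 | 33.9 |
| spring | 3.00 | 53.6 | 34.5 |

(standard deviation of a reading: 0.5 percentage points)

- concentration of Z at 4.0 h, in M
- concentration of G at 4.0 h, in M
- concentration of L at 4.0 h, in M

Follow one molecule of L. If J is not consumed and both steps run in proportion to [J] and to what they turn, each step is pseudo-first-order at fixed [J], and the molecule's chance per hour at each fork scales with [J]. With the charge of L held, its fate then depends on the product [J]·t, so runs with different [J] should share one master curve. I therefore shift every flask onto the autumn run: its time multiplied by its [J] and divided by the autumn [J]. For this flask that gives 2.83 h, the autumn time.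

But is the shift true? Spring's reading at 1.50 h has an autumn time of 2.31 h, where a straight line between the autumn readings gives G 30.0%. Spring read 30.7%, a gap of 0.72 percentage points against a scatter of 0.5 points, so the shift passes.

Still, this flask runs longer than any reading, and a slowly dying J would make the longer run lag. Autumn, which took longer to reach this point, does lie lower than spring. Taking that whole gap as loss and doubling it for the flask's longer clock, I allow 1.4 points on G.

The line between the autumn readings at 2.00 h and 3.00 h gives this flask Z 54.1%, G 32.3% and L 13.6%. G rose more in the hour before that stretch than during it, so my line reads G somewhat low.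

The forecast says 0.0545 M of Z, 0.0325 M of G and 0.013 M of L, since “the two runs merge onto one smooth curve”; it lies a little above my Z and G, and below my L. The flask gives 0.0546 M of Z, 0.0329 M of G and 0.0126 M of L.

    L + J ⇌ Z + J, rate k1*[L]*[J] forward; the back reaction follows from the equilibrium constant (K = 4.70, k = 1.90 M⁻¹ s⁻¹)
    Z + J ⇌ G + J, rate k2*[J]*[Z] forward; the back reaction follows from the equilibrium constant (K = 0.660, k = 0.680 M⁻¹ s⁻¹)

At an autumn time of 2.83 h, this flask is close to rest but not at it: ten times the time, an autumn time of 28.3 h, takes Z from 54.6% to 53.4%, G from 32.9% to 35.2% and L from 12.6% to 11.4%. The same charge read at 2.5 h has an autumn time of 1.77 h, so the autumn readings at 1.00 h and 2.00 h give Z 55.9% and G 26.0%. That flask holds 56.5% of Z and 27.1% of G.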